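**Retrosynthetic overview**
1. C6=C7 (E) is the only C=C inside the 14-membered carbocycle. Ring-closing metathesis opens it to seco-diene 25, which already carries all seven stereocentres, the γ-lactone, the oxirane, the acetate and the free C8-OH. The closure is the last step and needs no protecting group.
2. Enabling feature: C6=C7 lies between the quaternary carbinol C8 (free allylic OH, forces E) and C5H2 on the quaternary oxirane carbon C4. The trans C3–C4 oxirane keeps a C6 alkylidene away from the exocyclic C15=C17 of the lactone ring, because a seven-membered ring across a trans-epoxide cannot form.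
3. C3–C4 oxirane: reagent-controlled Shi epoxidation of the only trisubstituted olefin of 24. It is done after the lactone has tied up O14, so no epoxy-alcohol cyclisation is possible.
4. C1–C14 and O14–C16: chelation-controlled indium Barbier union of hydroxy aldehyde 12 with achiral bromide 21 (C1–C6, C15–C17). In 12 (C7–C14), C12 comes from (S)-citronellal, C13 from proline aminoxylation and C8 from Sharpless epoxidation. The union sets C1 and C14 and gives the cis-lactone.
5. Ring order: γ-lactone (step 15), oxirane (step 17), 14-membered carbocycle (step 18).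

Key step: step 18

Remark: cembrane numbering is used. C1 = lactone β-CH at the ring fusion, C2 = CH2, C3/C4 = oxirane CH/C(CH3), C5 = CH2, C6=C7, C8 = C(CH3)OH, C9–C11 = CH2, C12 = CH(CH3), C13 = CH(OAc), C14 = lactone O–CH, C15=C17 = exocyclic methylene, C16 = lactone C=O. Compounds 1, 13 and 18 are taken as commercial.

**Step 1**
Reactants: 1 (S)-citronellal
Product: 3 (2R,3S)-2-(anilinooxy)-3,7-dimethyloct-6-en-1-ol, via anilinooxy aldehyde 2 (not isolated)
Conditions: PhNO, L-proline (20 mol %), CHCl3, 4 °C; then NaBH4, MeOH, 0 °C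
Reagents that add atoms: nitrosobenzene, O=Nc1ccccc1
Why: Organocatalytic α-aminoxylation (proline enamine catalysis): the carboxylic acid of the L-proline enamine steers PhN=O to one enamine face, so catalyst control should set C13 as R whatever the resident C12 centre prefers, and borohydride traps the labile aldehyde.

**Step 2**
Reactants: 3 (2R,3S)-2-(anilinooxy)-3,7-dimethyloct-6-en-1-ol
Product: 4 (2R,3S)-3,7-dimethyloct-6-ene-1,2-diol
Conditions: Zn dust, AcOH, rt
Reagents that add atoms: none
Why: Reductive N–O cleavage with zinc in acetic acid frees the C13 hydroxyl and touches neither the olefin nor the two stereocentres.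

**Step 3**
Reactants: 4 (2R,3S)-3,7-dimethyloct-6-ene-1,2-diol
Product: 5 (4R)-2,2-dimethyl-4-[(2S)-6-methylhept-5-en-2-yl]-1,3-dioxolane
Conditions: Me2C(OMe)2, PPTS (cat.), CH2Cl2, rt
Reagents that add atoms: 2,2-dimethoxypropane, COC(C)(C)OC
Why: Acid-catalysed transketalisation (acetonide formation) masks O13 and O14 together for the oxidations and the hydride step that follow.

**Step 4**
Reactants: 5 (4R)-2,2-dimethyl-4-[(2S)-6-methylhept-5-en-2-yl]-1,3-dioxolane
Product: 6 (2E,6S)-6-[(4R)-2,2-dimethyl-1,3-dioxolan-4-yl]-2-methylhept-2-en-1-ol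
Conditions: SeO2 (cat.), t-BuOOH, salicylic acid (cat.), CH2Cl2, 0 °C to rt
Reagents that add atoms: tert-butyl hydroperoxide, CC(C)(C)OO
Why: Selenium dioxide allylic oxidation (ene reaction, then [2,3]-sigmatropic shift) attacks the E-methyl group of a trisubstituted olefin and should give the (E)-allylic alcohol, which turns that methyl into C7.

**Step 5**
Reactants: 6 (2E,6S)-6-[(4R)-2,2-dimethyl-1,3-dioxolan-4-yl]-2-methylhept-2-en-1-ol
Product: 7 [(2S,3S)-3-{(3S)-3-[(4R)-2,2-dimethyl-1,3-dioxolan-4-yl]butyl}-2-methyloxiran-2-yl]methanol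
Conditions: Ti(OiPr)4 (10 mol %), L-(+)-DET (12 mol %), t-BuOOH, 4 Å MS, CH2Cl2, −20 °C
Reagents that add atoms: tert-butyl hydroperoxide, CC(C)(C)OO
Why: Sharpless asymmetric epoxidation: L-(+)-tartrate should give the (2S,3S)-epoxy alcohol by reagent control, which fixes the C8–O bond in the sense that reads R once C9 is reduced.

**Step 6**
Reactants: 7 [(2S,3S)-3-{(3S)-3-[(4R)-2,2-dimethyl-1,3-dioxolan-4-yl]butyl}-2-methyloxiran-2-yl]methanol
Product: 8 (2R,6S)-6-[(4R)-2,2-dimethyl-1,3-dioxolan-4-yl]-2-methylheptane-1,2-diol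
Conditions: LiAlH4, THF, 0 °C to rt; aqueous work-up
Reagents that add atoms: none
Why: Hydride opening of a 2,3-epoxy alcohol: SN2 attack is possible only at the secondary C9 because C8 is fully substituted, so the C8–O bond and its configuration are kept and the 1,2-diol results.

**Step 7**
Reactants: 8 (2R,6S)-6-[(4R)-2,2-dimethyl-1,3-dioxolan-4-yl]-2-methylheptane-1,2-diol
Product: 9 (2R,6S)-6-[(4R)-2,2-dimethyl-1,3-dioxolan-4-yl]-2-hydroxy-2-methylheptanal
Conditions: IBX, DMSO, rt
Reagents that add atoms: none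
Why: IBX oxidation converts the primary alcohol of a vicinal diol to the aldehyde without glycol cleavage, and the tertiary carbinol cannot be oxidised.

**Step 8**
Reactants: 9 (2R,6S)-6-[(4R)-2,2-dimethyl-1,3-dioxolan-4-yl]-2-hydroxy-2-methylheptanal
Product: 10 (3R,7S)-7-[(4R)-2,2-dimethyl-1,3-dioxolan-4-yl]-3-methyloct-1-en-3-ol
Conditions: MePPh3Br, KOt-Bu (3 equiv each), THF, 0 °C to rt
Reagents that add atoms: methyltriphenylphosphonium bromide, C[P+](c1ccccc1)(c1ccccc1)c1ccccc1.[Br-]
Why: Wittig methylenation with excess ylide (one equivalent is taken up by the free OH) builds the vinyl carbinol, and C8 bears no hydrogen and cannot epimerise.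

**Step 9**
Reactants: 10 (3R,7S)-7-[(4R)-2,2-dimethyl-1,3-dioxolan-4-yl]-3-methyloct-1-en-3-ol
Product: 11 (2R,3S,7R)-3,7-dimethylnon-8-ene-1,2,7-triol
Conditions: PPTS (cat.), MeOH, 40 °C
Reagents that add atoms: none
Why: Acid-catalysed transketalisation to methanol removes the acetonide under conditions too mild to ionise the tertiary allylic alcohol.

**Step 10**
Reactants: 11 (2R,3S,7R)-3,7-dimethylnon-8-ene-1,2,7-triol
Product: 12 (2R,3S,7R)-2,7-dihydroxy-3,7-dimethylnon-8-enal
Conditions: TEMPO (cat.), NCS, Bu4NCl (cat.), CH2Cl2/aq. NaHCO3 buffer, 0 °C; used crude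
Reagents that add atoms: none
Why: Oxoammonium (TEMPO) oxidation is sterically selective for the primary over the secondary carbinol, and the buffered two-phase medium limits enolisation at C13.

**Step 11**
Reactants: 13 pent-1-en-4-yne
Product: 16 (3E)-4-methylhepta-3,6-dien-1-ol, via alkenyl(dimethyl)alane 14 (not isolated), via lithium alanate 15 (not isolated)
Conditions: Me3Al, Cp2ZrCl2 (cat.), CH2Cl2, 0 °C to rt; volatiles removed; n-BuLi, hexane/THF, −78 °C; oxirane, −78 to 0 °C
Reagents that add atoms: trimethylaluminium, C[Al](C)C; oxirane, C1CO1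
Why: Negishi zirconium-catalysed carboalumination adds Me–Al syn to the alkyne only, and the derived ate complex opens oxirane with retention of olefin geometry, which sets the E-trisubstituted C3=C4.

**Step 12**
Reactants: 16 (3E)-4-methylhepta-3,6-dien-1-ol
Product: 17 (3E)-4-methylhepta-3,6-dienal
Conditions: Dess–Martin periodinane, CH2Cl2, 0 °C; used at once
Reagents that add atoms: none
Why: Dess–Martin oxidation is fast and non-basic, so the β,γ-unsaturated aldehyde should not slip into conjugation.

**Step 13**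
Reactants: 17 (3E)-4-methylhepta-3,6-dienal; 18 methyl propiolate
Product: 20 methyl (5E)-3-hydroxy-6-methyl-2-methylidenenona-5,8-dienoate (racemic), via vinylalane 19 (not isolated)
Conditions: 18, DIBAL-H, NMO, THF, 0 °C; then 17, 0 °C to rt
Reagents that add atoms: none
Why: Hydroalumination of the propiolate gives the α-(methoxycarbonyl)vinylalane, which adds to the aldehyde as a non-basic equivalent of the Morita–Baylis–Hillman reaction, and the racemic carbinol centre is erased in step 14.

**Step 14**
Reactants: 20 methyl (5E)-3-hydroxy-6-methyl-2-methylidenenona-5,8-dienoate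
Product: 21 methyl (2Z,5E)-2-(bromomethyl)-6-methylnona-2,5,8-trienoate
Conditions: NBS, Me2S, CH2Cl2, 0 °C to rt
Reagents that add atoms: N-bromosuccinimide, O=C1CCC(=O)N1Br
Why: SN2′ bromination of a Baylis–Hillman alcohol through its alkoxysulfonium salt should give the thermodynamic Z-bromide (C2 cis to CH2Br) under neutral conditions that spare the skipped diene.

**Step 15**
Reactants: 12 (2R,3S,7R)-2,7-dihydroxy-3,7-dimethylnon-8-enal; 21 methyl (2Z,5E)-2-(bromomethyl)-6-methylnona-2,5,8-trienoate
Product: 23 (4S,5R)-5-[(1R,2S,6R)-1,6-dihydroxy-2,6-dimethyloct-7-en-1-yl]-4-[(2E)-3-methylhexa-2,5-dien-1-yl]-3-methylideneoxolan-2-one, via triol ester 22 (not isolated)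
Conditions: In powder, THF/H2O 1:1, rt; extraction; PPTS (cat.), CH2Cl2, rt
Reagents that add atoms: none
Why: Indium Barbier allylation in water (Dreiding–Schmidt-type lactone synthesis): indium is held between the free C13-OH and the aldehyde oxygen, so the γ-carbon C1 of the geometrically fixed Z-allylindium should attack anti to the C12 branch (13,14-syn) through a chair that gives the 1,14-syn adduct, and PPTS then closes the thermodynamically preferred five-membered cis-lactone on O14 rather than a δ-lactone on O13.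

**Step 16**
Reactants: 23 (4S,5R)-5-[(1R,2S,6R)-1,6-dihydroxy-2,6-dimethyloct-7-en-1-yl]-4-[(2E)-3-methylhexa-2,5-dien-1-yl]-3-methylideneoxolan-2-one
Product: 24 (1R,2S,6R)-6-hydroxy-2,6-dimethyl-1-{(2R,3S)-3-[(2E)-3-methylhexa-2,5-dien-1-yl]-4-methylidene-5-oxooxolan-2-yl}oct-7-en-1-yl acetate
Conditions: Ac2O, pyridine, DMAP (cat.), CH2Cl2, 0 °C
Reagents that add atoms: acetic anhydride, CC(=O)OC(C)=O
Why: Acylation is selective for the secondary C13-OH, since the tertiary allylic C8-OH reacts far more slowly at 0 °C.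

**Step 17**
Reactants: 24 the seco-triene acetate of step 16
Product: 25 (1R,2S,6R)-6-hydroxy-2,6-dimethyl-1-[(2R,3S)-3-{[(2R,3R)-3-methyl-3-(prop-2-en-1-yl)oxiran-2-yl]methyl}-4-methylidene-5-oxooxolan-2-yl]oct-7-en-1-yl acetate
Conditions: D-fructose-derived Shi ketone (30 mol %), Oxone, K2CO3, Bu4NHSO4 (cat.), MeCN/DMM/aq. borate buffer, 0 °C
Reagents that add atoms: potassium peroxymonosulfate (Oxone), [K+].[O-]S(=O)(=O)OO
Why: Shi epoxidation (chiral dioxirane, spiro transition state): the electrophilic oxidant picks the only trisubstituted, electron-rich olefin C3=C4, leaves the two monosubstituted olefins and the electron-poor C15=C17 alone, and the D-fructose-derived ketone should give the (3R,4R)-epoxide by reagent control.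

**Step 18**
Reactants: 25 the seco-diene of step 17
Product: 26 (1S,3R,4R,6E,8R,12S,13R,14R)-13-acetoxy-3,4-epoxy-8-hydroxycembra-6,15(17)-dien-16,14-olide (target)
Conditions: Hoveyda–Grubbs II (10 mol %, syringe pump), 1,4-benzoquinone (20 mol %), toluene (0.5 mM), 80 °C, Ar sparge
Reagents that add atoms: none
Why: Macrocyclic ring-closing olefin metathesis of a terminal diene ([2+2]/retro-[2+2] cycles): the catalyst loads on the unhindered allyl CH=CH2 at C6, and this alkylidene is captured by the C7 vinyl group of the free tertiary allylic alcohol, whose hydroxyl is known to speed up such closures, with loss of ethene. One ring closes, the 14-membered carbocycle, by union of the two terminal CH=CH2 groups at C6=C7; lactone and oxirane are already in place, so the product is the target itself and no protecting group has to be removed. No stereocentre is formed; the E geometry is controlled by the quaternary C8 (a Z olefin would press C5 against CH3 and OH of C8) and by the reversibility of the reaction under ethene removal, which drains towards the less strained E-cyclotetradecene. The step needs selection among three C=C: C15=C17 is 1,1-disubstituted and electron-poor and therefore slow, and its only short closure with C6 would place the trans C3–C4 oxirane in a seven-membered ring, which is geometrically excluded. High dilution and slow catalyst addition hold back dimerisation at the allyl end, and benzoquinone suppresses Ru–H isomerisation of the allylic C5 position.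

**Compound list**
1 | (S)-citronellal | O=CC[C@@H](C)CCC=C(C)C | starting material
2 | (2R,3S)-2-(anilinooxy)-3,7-dimethyloct-6-enal | O=C[C@H](ONc1ccccc1)[C@@H](C)CCC=C(C)C | intermediate
3 | (2R,3S)-2-(anilinooxy)-3,7-dimethyloct-6-en-1-ol | OC[C@H](ONc1ccccc1)[C@@H](C)CCC=C(C)C | intermediate
4 | (2R,3S)-3,7-dimethyloct-6-ene-1,2-diol | OC[C@H](O)[C@@H](C)CCC=C(C)C | intermediate
5 | (4R)-2,2-dimethyl-4-[(2S)-6-methylhept-5-en-2-yl]-1,3-dioxolane | CC1(C)OC[C@H](O1)[C@@H](C)CCC=C(C)C | intermediate
6 | (2E,6S)-6-[(4R)-2,2-dimethyl-1,3-dioxolan-4-yl]-2-methylhept-2-en-1-ol | CC1(C)OC[C@H](O1)[C@@H](C)CC/C=C(\C)CO | intermediate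
7 | [(2S,3S)-3-{(3S)-3-[(4R)-2,2-dimethyl-1,3-dioxolan-4-yl]butyl}-2-methyloxiran-2-yl]methanol | CC1(C)OC[C@H](O1)[C@@H](C)CC[C@@H]2O[C@@]2(C)CO | intermediate
8 | (2R,6S)-6-[(4R)-2,2-dimethyl-1,3-dioxolan-4-yl]-2-methylheptane-1,2-diol | CC1(C)OC[C@H](O1)[C@@H](C)CCC[C@@](C)(O)CO | intermediate
9 | (2R,6S)-6-[(4R)-2,2-dimethyl-1,3-dioxolan-4-yl]-2-hydroxy-2-methylheptanal | CC1(C)OC[C@H](O1)[C@@H](C)CCC[C@@](C)(O)C=O | intermediate
10 | (3R,7S)-7-[(4R)-2,2-dimethyl-1,3-dioxolan-4-yl]-3-methyloct-1-en-3-ol | CC1(C)OC[C@H](O1)[C@@H](C)CCC[C@@](C)(O)C=C | intermediate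
11 | (2R,3S,7R)-3,7-dimethylnon-8-ene-1,2,7-triol | OC[C@H](O)[C@@H](C)CCC[C@@](C)(O)C=C | intermediate
12 | (2R,3S,7R)-2,7-dihydroxy-3,7-dimethylnon-8-enal | O=C[C@H](O)[C@@H](C)CCC[C@@](C)(O)C=C | intermediate
13 | pent-1-en-4-yne | C=CCC#C | starting material
14 | dimethyl[(1E)-2-methylpenta-1,4-dien-1-yl]alane | C=CC/C(C)=C/[Al](C)C | intermediate
15 | lithium butyl(dimethyl)[(1E)-2-methylpenta-1,4-dien-1-yl]alanate | [Li+].C=CC/C(C)=C/[Al-](C)(C)CCCC | intermediate
16 | (3E)-4-methylhepta-3,6-dien-1-ol | OCC/C=C(\C)CC=C | intermediate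
17 | (3E)-4-methylhepta-3,6-dienal | O=CC/C=C(\C)CC=C | intermediate
18 | methyl propiolate | C#CC(=O)OC | starting material
19 | methyl 2-(diisobutylalumanyl)prop-2-enoate | COC(=O)C(=C)[Al](CC(C)C)CC(C)C | intermediate
20 | methyl (5E)-3-hydroxy-6-methyl-2-methylidenenona-5,8-dienoate (racemic) | COC(=O)C(=C)C(O)C/C=C(\C)CC=C | intermediate
21 | methyl (2Z,5E)-2-(bromomethyl)-6-methylnona-2,5,8-trienoate | C=CC/C(C)=C/C/C=C(\CBr)C(=O)OC | intermediate
22 | methyl (3S,4R,5R,6S,10R)-4,5,10-trihydroxy-6,10-dimethyl-2-methylidene-3-[(2E)-3-methylhexa-2,5-dien-1-yl]dodec-11-enoate | COC(=O)C(=C)[C@H](C/C=C(\C)CC=C)[C@@H](O)[C@H](O)[C@@H](C)CCC[C@@](C)(O)C=C | intermediate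
23 | (4S,5R)-5-[(1R,2S,6R)-1,6-dihydroxy-2,6-dimethyloct-7-en-1-yl]-4-[(2E)-3-methylhexa-2,5-dien-1-yl]-3-methylideneoxolan-2-one | C=C1C(=O)O[C@@H]([C@H](O)[C@@H](C)CCC[C@@](C)(O)C=C)[C@H]1C/C=C(\C)CC=C | intermediate
24 | C13 acetate of 23 (seco-triene acetate) | C=C1C(=O)O[C@@H]([C@H](OC(C)=O)[C@@H](C)CCC[C@@](C)(O)C=C)[C@H]1C/C=C(\C)CC=C | intermediate
25 | (3R,4R)-epoxide of 24 (seco-diene) | C=C1C(=O)O[C@@H]([C@H](OC(C)=O)[C@@H](C)CCC[C@@](C)(O)C=C)[C@H]1C[C@H]2O[C@]2(C)CC=C | intermediate
26 | (1S,3R,4R,6E,8R,12S,13R,14R)-13-acetoxy-3,4-epoxy-8-hydroxycembra-6,15(17)-dien-16,14-olide | C=C1C(=O)O[C@H]2[C@H](OC(C)=O)[C@@H](C)CCC[C@@](C)(O)/C=C/C[C@@]3(C)O[C@@H]3C[C@@H]12 | target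

Total step count: 18. Longest linear sequence: 14 steps (steps 1–10 and 15–18).

**Steps most likely to fail**

Step 18 (ring-closing metathesis). Intermolecular metathesis at the unhindered allyl end may outrun the closure onto the hindered vinyl carbinol. The exocyclic methylene may also bind or consume the catalyst. The fallback takes the methylene out of play before the closure and sets out from 25.
- Conjugate addition of PhSH (Et3N cat., CH2Cl2, 0 °C) should give the seco sulfide F1, as C15 epimers of no consequence.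
- The same metathesis should then give the macrocyclic sulfide F2.
- mCPBA (1 equiv, −78 °C) should give the sulfoxide F3.
- Thermal syn-elimination (toluene, 90 °C, CaCO3), for which C15–H is the only β-hydrogen, brings the route back at 26.

Step 15 (indium union). Facial selectivity at C14 is lost if the indium chelate is not maintained in the aqueous medium, and closure on O13 may compete. The fallback replaces the aqueous chelate by a Lewis-acid chelate of an ether oxygen. It sets out from 11 and 21.
- Triol 11 with anisaldehyde dimethyl acetal and PPTS should give the p-methoxybenzylidene acetal F4.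
- DIBAL-H (CH2Cl2, −78 to 0 °C) should open it to the secondary PMB ether F5, which carries a free primary OH.
- Dess–Martin oxidation should give the α-PMB-oxy aldehyde F6.
- Bromide 21 with Bu3SnLi/CuBr·SMe2 (THF, −78 °C) should give the allylstannane F7.
- MgBr2·OEt2 (CH2Cl2, −25 °C) should join F6 and F7 by a chelation-controlled SE2′ addition through an open, syn-selective transition state, giving the hydroxy ester F8.
- PPTS should close the PMB-protected lactone F9, in which only O14 is free to acylate.
- DDQ (CH2Cl2/pH 7 buffer) returns to the route at 23.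

Step 10 (selective oxidation). Over-oxidation, enolisation at C13 or hemiacetal oligomerisation of the free hydroxy aldehyde may erode the material. The fallback avoids the oxidation of a free diol and sets out from 11.
- TESCl and imidazole (2.2 equiv) should give the bis-TES ether F10.
- Swern conditions, which cleave and oxidise primary TES ethers selectively, should give the α-TES-oxy aldehyde F11.
- AcOH/THF/H2O at 0 °C, just before use, returns to the route at 12.

**Further compounds**
F1 | step 18 | seco sulfide (PhSH adduct of 25, C15 epimers) | S(c1ccccc1)CC2C(=O)O[C@@H]([C@H](OC(C)=O)[C@@H](C)CCC[C@@](C)(O)C=C)[C@H]2C[C@H]3O[C@]3(C)CC=C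
F2 | step 18 | macrocyclic sulfide (17-phenylthio-15,17-dihydro derivative of 26) | S(c1ccccc1)CC2C(=O)O[C@H]3[C@H](OC(C)=O)[C@@H](C)CCC[C@@](C)(O)/C=C/C[C@@]4(C)O[C@@H]4C[C@@H]23
F3 | step 18 | macrocyclic sulfoxide | O=S(c1ccccc1)CC2C(=O)O[C@H]3[C@H](OC(C)=O)[C@@H](C)CCC[C@@](C)(O)/C=C/C[C@@]4(C)O[C@@H]4C[C@@H]23
F4 | step 15 | p-methoxybenzylidene acetal of 11 | COc1ccc(cc1)C2OC[C@H](O2)[C@@H](C)CCC[C@@](C)(O)C=C
F5 | step 15 | (2R,3S,7R)-2-(4-methoxybenzyloxy)-3,7-dimethylnon-8-ene-1,7-diol | OC[C@H](OCc1ccc(OC)cc1)[C@@H](C)CCC[C@@](C)(O)C=C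
F6 | step 15 | (2R,3S,7R)-7-hydroxy-2-(4-methoxybenzyloxy)-3,7-dimethylnon-8-enal | O=C[C@H](OCc1ccc(OC)cc1)[C@@H](C)CCC[C@@](C)(O)C=C
F7 | step 15 | methyl (2Z,5E)-6-methyl-2-[(tributylstannyl)methyl]nona-2,5,8-trienoate | C=CC/C(C)=C/C/C=C(\C[Sn](CCCC)(CCCC)CCCC)C(=O)OC
F8 | step 15 | C13 PMB ether of 22 | COC(=O)C(=C)[C@H](C/C=C(\C)CC=C)[C@@H](O)[C@H](OCc1ccc(OC)cc1)[C@@H](C)CCC[C@@](C)(O)C=C
F9 | step 15 | C13 PMB ether of 23 | C=C1C(=O)O[C@@H]([C@H](OCc2ccc(OC)cc2)[C@@H](C)CCC[C@@](C)(O)C=C)[C@H]1C/C=C(\C)CC=C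
F10 | step 10 | 1,2-bis(triethylsilyl) ether of 11 | CC[Si](CC)(CC)OC[C@H](O[Si](CC)(CC)CC)[C@@H](C)CCC[C@@](C)(O)C=C
F11 | step 10 | (2R,3S,7R)-7-hydroxy-3,7-dimethyl-2-(triethylsilyloxy)non-8-enal | O=C[C@H](O[Si](CC)(CC)CC)[C@@H](C)CCC[C@@](C)(O)C=C
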